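Read backwards, the oxolane of the target (O1, C2 carrying ring A, C3 carrying the CH2O-ester, C4 carrying the ring-B benzyl group, C5) is a reduced and re-closed γ-alkoxybutanolide. C5 was the lactone carbonyl, C4 its α-carbon, C3 its β-carbon, the exocyclic CH2O carbon the acetal centre, and C2 an aroyl-anion carbon. One three-component operation adds a lithiated ring-A dithiane to a menthyloxybutenolide and benzylates the enolate. This forges C2–C3 and C4–CH2 and sets C3 and C4 from the acetal. Its precursors are the crystalline (5R)-butenolide, an aryl dithiane and a benzylic bromide. Unmasking, global reduction and cationic O1–C2 closure then place ring A trans to the C3 substituent.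

Key step: step 6

Remark: O1 and C2–C5 always refer to the oxolane of the target, ring A is the aryl group on C2 and ring B the aryl group of the C4 benzyl substituent; triol 15 is carried as a mixture of carbinol epimers because step 9 erases and resets that centre.

Step 1
Reactants: 1 furfural
Product: 3 5-hydroxy-2(5H)-furanone (racemic), via furfural endoperoxide 2 (not isolated)
Conditions: O2, methylene blue (cat.), visible light, MeOH, 0–20 °C
Reagents that add atoms: oxygen, O=O
Why: Singlet oxygen adds across the furan diene in a [4+2] cycloaddition and methanol then cleaves the formyl group from endoperoxide 2 (dye-sensitised photo-oxygenation of furfural); the racemic pseudo-acid is acceptable because its acetal carbon is equilibrated in step 2.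

Step 2
Reactants: 3 5-hydroxy-2(5H)-furanone; 4 (−)-menthol
Product: 5 (5R)-5-(l-menthyloxy)-2(5H)-furanone
Conditions: CSA (cat.), toluene, reflux, Dean–Stark; crystallisation from hexane, mother liquor re-equilibrated with acid
Reagents that add atoms: none
Why: Acid-catalysed acetalisation of the pseudo-acid gives two acetal epimers that interconvert under acid, and the (5R)-epimer should be the crystalline one, so the acetal stereocentre is set by crystallisation from an equilibrating epimer pair.

Step 3
Reactants: 6 O-benzylvanillin; 7 propane-1,3-dithiol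
Product: 8 2-(4-benzyloxy-3-methoxyphenyl)-1,3-dithiane
Conditions: BF3·OEt2 (cat.), CH2Cl2, 0 °C to rt
Reagents that add atoms: none
Why: Lewis-acid-catalysed thioacetalisation of an aromatic aldehyde turns the future C2 into an acyl-anion equivalent (Corey–Seebach umpolung) and leaves the benzyl ether untouched.

Step 4
Reactants: 6 O-benzylvanillin
Product: 9 4-benzyloxy-3-methoxybenzyl alcohol
Conditions: NaBH4, MeOH, 0 °C
Reagents that add atoms: none
Why: Borohydride reduction of an aromatic aldehyde is fast and touches no other group in the molecule.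

Step 5
Reactants: 9 4-benzyloxy-3-methoxybenzyl alcohol
Product: 10 4-benzyloxy-3-methoxybenzyl bromide
Conditions: PBr3, Et2O, 0 °C; used freshly
Reagents that add atoms: PBr3, BrP(Br)Br
Why: The benzylic alcohol is brominated through its phosphite ester by bromide displacement, and the electron-rich bromide is used at once because it ionises easily on storage.

Step 6
Reactants: 8 2-(4-benzyloxy-3-methoxyphenyl)-1,3-dithiane; 5 (5R)-5-(l-menthyloxy)-2(5H)-furanone; 10 4-benzyloxy-3-methoxybenzyl bromide
Product: 13 (3R,4R,5R)-3-(4-benzyloxy-3-methoxybenzyl)-4-[2-(4-benzyloxy-3-methoxyphenyl)-1,3-dithian-2-yl]-5-(l-menthyloxy)dihydrofuran-2(3H)-one, via 2-lithio dithiane 11 (not isolated), via lithium lactone enolate 12 (not isolated)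
Conditions: n-BuLi, THF, −78 to −20 °C; 5, −90 °C; then 10, DMPU, −78 °C to rt
Reagents that add atoms: none
Why: The sulfur- and aryl-stabilised carbanion 11 is a soft nucleophile that attacks the β-carbon of butenolide 5, and the lithium enolate 12 so formed is alkylated in the same flask by the reactive benzylic bromide 10 in an SN2 step; this is the established tandem Michael addition–enolate alkylation of butenolides used for lignan skeletons. No ring is closed, and two C–C bonds are made (C2–C3 and C4–CH2 of the ring-B benzyl group). The β-stereocentre (future C3) is controlled by the acetal carbon, because the menthyloxy group blocks one face of the flat butenolide and the nucleophile enters anti to it. The α-stereocentre (future C4) is controlled by the very large aryl-dithianyl group just installed, which directs the bromide to the opposite enolate face and gives the all-trans lactone, also the thermodynamically preferred arrangement. The step needs 1,4- over 1,2-addition, secured by charge delocalisation in 11 and the low temperature. It also needs C-alkylation faster than proton exchange, secured by the lithium counter-ion, the DMPU cosolvent and the high SN2 reactivity of 10.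

Step 7
Reactants: 13 trans-disubstituted menthyloxy lactone
Product: 14 (3R,4R,5R)-4-(4-benzyloxy-3-methoxybenzoyl)-3-(4-benzyloxy-3-methoxybenzyl)-5-(l-menthyloxy)dihydrofuran-2(3H)-one
Conditions: HgO, BF3·OEt2, aq. THF, rt
Reagents that add atoms: water, O
Why: Thiophilic divalent mercury activates the C–S bonds and water supplies the carbonyl oxygen (mercury-assisted dithiane hydrolysis), under mild conditions that should spare the acetal and lactone and leave C3 in its already most stable all-trans arrangement.

Step 8
Reactants: 14 keto lactone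
Product: 15 (2R,3R)-2-[(4-benzyloxy-3-methoxyphenyl)(hydroxy)methyl]-3-(4-benzyloxy-3-methoxybenzyl)butane-1,4-diol (carbinol epimers)
Conditions: LiAlH4, THF, 0 °C to rt; aq. NaOH work-up
Reagents that add atoms: none
Why: Exhaustive hydride reduction converts the ketone into the carbinol, the lactone carbonyl (C5) into CH2OH and the acetal carbon, unmasked as an aldehyde once the ring opens and menthoxide leaves, into the second CH2OH; C3 and C4 are untouched and the unselective new carbinol centre is irrelevant.

Step 9
Reactants: 15 triol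
Product: 16 [(2S,3R,4R)-2-(4-benzyloxy-3-methoxyphenyl)-4-(4-benzyloxy-3-methoxybenzyl)oxolan-3-yl]methanol (di-O-benzyl-(+)-lariciresinol)
Conditions: CSA (cat.), CH2Cl2 (dilute), 0 °C, quenched with Et3N at full conversion
Reagents that add atoms: none
Why: Mild acid ionises only the p-alkoxybenzylic carbinol, and the C5 hydroxyl traps the planar cation in a five-membered SN1 cycloetherification, the other primary hydroxyl being able to give only an oxetane; both carbinol epimers therefore converge and C2 is set (S) under substrate control, ring A ending trans to the C3 and C4 substituents because the alternative all-cis oxolane is strongly congested.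

Step 10
Reactants: 16 di-O-benzyl-(+)-lariciresinol; 17 isovaleryl chloride
Product: 18 [(2S,3R,4R)-2-(4-benzyloxy-3-methoxyphenyl)-4-(4-benzyloxy-3-methoxybenzyl)oxolan-3-yl]methyl 3-methylbutanoate
Conditions: Et3N, DMAP (cat.), CH2Cl2, 0 °C to rt
Reagents that add atoms: none
Why: DMAP-catalysed acylation meets a single free hydroxyl group, so no regiochemical question arises and no stereocentre is involved.

Step 11
Reactants: 18 di-O-benzyl ester
Product: 19 (+)-9'-isovaleroxylariciresinol
Conditions: H2 (1 atm), 10% Pd/C, EtOAc, rt, stopped at full conversion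
Reagents that add atoms: none
Why: Catalytic hydrogenolysis cleaves the two unhindered aryl benzyl ethers much faster than the hindered secondary benzylic C2–O1 bond under neutral conditions at atmospheric pressure, and the ester and all three stereocentres are unaffected.

Compound list
1 | furfural | O=Cc1ccco1 | starting material
2 | furfural endoperoxide (2,3,7-trioxabicyclo[2.2.1]hept-5-ene-1-carbaldehyde, racemic) | O=CC12C=CC(OO1)O2 | intermediate
3 | 5-hydroxy-2(5H)-furanone (racemic) | O=C1OC(O)C=C1 | intermediate
4 | (−)-menthol | CC(C)[C@@H]1CC[C@@H](C)C[C@H]1O | starting material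
5 | (5R)-5-(l-menthyloxy)-2(5H)-furanone | O=C1O[C@@H](O[C@@H]2C[C@H](C)CC[C@H]2C(C)C)C=C1 | intermediate
6 | O-benzylvanillin | COc1cc(C=O)ccc1OCc1ccccc1 | starting material
7 | propane-1,3-dithiol | SCCCS | starting material
8 | 2-(4-benzyloxy-3-methoxyphenyl)-1,3-dithiane | COc1cc(C2SCCCS2)ccc1OCc1ccccc1 | intermediate
9 | 4-benzyloxy-3-methoxybenzyl alcohol | COc1cc(CO)ccc1OCc1ccccc1 | intermediate
10 | 4-benzyloxy-3-methoxybenzyl bromide | COc1cc(CBr)ccc1OCc1ccccc1 | intermediate
11 | 2-lithio-2-(4-benzyloxy-3-methoxyphenyl)-1,3-dithiane | COc1cc(C2([Li])SCCCS2)ccc1OCc1ccccc1 | intermediate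
12 | lithium enolate of the (4R,5R)-β-dithianyl menthyloxy lactone | [Li]OC1=C[C@@H](C2(c3ccc(OCc4ccccc4)c(OC)c3)SCCCS2)[C@H](O[C@@H]2C[C@H](C)CC[C@H]2C(C)C)O1 | intermediate
13 | (3R,4R,5R)-3-(4-benzyloxy-3-methoxybenzyl)-4-[2-(4-benzyloxy-3-methoxyphenyl)-1,3-dithian-2-yl]-5-(l-menthyloxy)dihydrofuran-2(3H)-one | COc1cc(C[C@H]2C(=O)O[C@@H](O[C@@H]3C[C@H](C)CC[C@H]3C(C)C)[C@@H]2C2(c3ccc(OCc4ccccc4)c(OC)c3)SCCCS2)ccc1OCc1ccccc1 | intermediate
14 | (3R,4R,5R)-4-(4-benzyloxy-3-methoxybenzoyl)-3-(4-benzyloxy-3-methoxybenzyl)-5-(l-menthyloxy)dihydrofuran-2(3H)-one | COc1cc(C[C@H]2C(=O)O[C@@H](O[C@@H]3C[C@H](C)CC[C@H]3C(C)C)[C@@H]2C(=O)c2ccc(OCc3ccccc3)c(OC)c2)ccc1OCc1ccccc1 | intermediate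
15 | (2R,3R)-2-[(4-benzyloxy-3-methoxyphenyl)(hydroxy)methyl]-3-(4-benzyloxy-3-methoxybenzyl)butane-1,4-diol, carbinol epimers | COc1cc(C[C@@H](CO)[C@H](CO)C(O)c2ccc(OCc3ccccc3)c(OC)c2)ccc1OCc1ccccc1 | intermediate
16 | [(2S,3R,4R)-2-(4-benzyloxy-3-methoxyphenyl)-4-(4-benzyloxy-3-methoxybenzyl)oxolan-3-yl]methanol | COc1cc(C[C@H]2CO[C@H](c3ccc(OCc4ccccc4)c(OC)c3)[C@H]2CO)ccc1OCc1ccccc1 | intermediate
17 | isovaleryl chloride | CC(C)CC(=O)Cl | starting material
18 | [(2S,3R,4R)-2-(4-benzyloxy-3-methoxyphenyl)-4-(4-benzyloxy-3-methoxybenzyl)oxolan-3-yl]methyl 3-methylbutanoate | COc1cc(C[C@H]2CO[C@H](c3ccc(OCc4ccccc4)c(OC)c3)[C@H]2COC(=O)CC(C)C)ccc1OCc1ccccc1 | intermediate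
19 | (+)-9'-isovaleroxylariciresinol, [(2S,3R,4R)-2-(4-hydroxy-3-methoxyphenyl)-4-(4-hydroxy-3-methoxybenzyl)oxolan-3-yl]methyl 3-methylbutanoate | COc1cc(C[C@H]2CO[C@H](c3ccc(O)c(OC)c3)[C@H]2COC(=O)CC(C)C)ccc1O | target

Total step count: 11.
Longest linear sequence: 8 steps (steps 4, 5, 6, 7, 8, 9, 10, 11 from 6; equally steps 1, 2, 6, 7, 8, 9, 10, 11 from 1).

Steps most likely to fail

1. Step 6.
- What may go wrong: slow alkylation of the crowded enolate, proton transfer that quenches the enolate before the second bond forms, or partial attack at the lactone carbonyl.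
- Fallback: divide the coupling into two separately purified and optimised operations. Setting out from 5 and 8, the lithiated dithiane is added as before, but the enolate is protonated with aqueous NH4Cl to give the monoadduct lactone F1. After purification this is re-enolised with LiN(i-Pr)2 in THF/DMPU at −78 °C and alkylated with 10 anti to the dithianyl group. The sequence comes back to the route at 13.

2. Step 9.
- What may go wrong: Friedel–Crafts closure of ring B onto the benzylic cation competing with oxygen trapping, or erosion of the facial selectivity of trapping through reversible ring opening.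
- Fallback: set C2 by reagent control and form O1–C5 at the acyl level, so that no free benzylic cation is generated while the O1–C2 bond and the C2 configuration are set.
- Setting out from 14, Corey–Bakshi–Shibata reduction gives the (S)-carbinol F2. It uses the (R)-B-methyl oxazaborolidine derived from diphenylprolinol and BH3·SMe2, with ring A acting as the large group.
- Brief treatment with CSA in wet THF moves the lactone onto the benzylic oxygen and unmasks the acetal carbon as the formyl lactone F3. This is reduced in the same flask with NaBH4 to the hydroxymethyl lactone F4.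
- i-Bu2AlH at −78 °C gives the lactol F5. Et3SiH with BF3·OEt2 at −78 °C then reduces the C5 oxocarbenium ion and comes back to the route at 16.

3. Step 7.
- What may go wrong: loss of the menthyloxy acetal under the Lewis acid, β-elimination of the acyloxy group next to the newly formed ketone, or incomplete cleavage of the hindered dithiane.
- Fallback: invert the order so that the sensitive acetal and lactone are gone before sulfur is removed. Setting out from 13, LiAlH4 in THF gives the dithiane diol F6. Mercury-assisted hydrolysis (HgO, BF3·OEt2, aq. THF) gives the hydroxy ketone F7. NaBH4 in MeOH reduces this and comes back to the route at 15.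

Further compounds
F1 | step 6 | (4R,5R)-4-[2-(4-benzyloxy-3-methoxyphenyl)-1,3-dithian-2-yl]-5-(l-menthyloxy)dihydrofuran-2(3H)-one | O=C1C[C@@H](C2(c3ccc(OCc4ccccc4)c(OC)c3)SCCCS2)[C@H](O[C@@H]2C[C@H](C)CC[C@H]2C(C)C)O1
F2 | step 9 | (3R,4S,5R)-3-(4-benzyloxy-3-methoxybenzyl)-4-[(S)-(4-benzyloxy-3-methoxyphenyl)(hydroxy)methyl]-5-(l-menthyloxy)dihydrofuran-2(3H)-one | COc1cc(C[C@H]2C(=O)O[C@@H](O[C@@H]3C[C@H](C)CC[C@H]3C(C)C)[C@@H]2[C@H](O)c2ccc(OCc3ccccc3)c(OC)c2)ccc1OCc1ccccc1
F3 | step 9 | (2S,3S,4R)-2-(4-benzyloxy-3-methoxyphenyl)-4-(4-benzyloxy-3-methoxybenzyl)-5-oxooxolane-3-carbaldehyde | COc1cc(C[C@H]2C(=O)O[C@H](c3ccc(OCc4ccccc4)c(OC)c3)[C@H]2C=O)ccc1OCc1ccccc1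
F4 | step 9 | (3R,4R,5S)-3-(4-benzyloxy-3-methoxybenzyl)-5-(4-benzyloxy-3-methoxyphenyl)-4-(hydroxymethyl)dihydrofuran-2(3H)-one | COc1cc(C[C@H]2C(=O)O[C@H](c3ccc(OCc4ccccc4)c(OC)c3)[C@H]2CO)ccc1OCc1ccccc1
F5 | step 9 | (3R,4R,5S)-3-(4-benzyloxy-3-methoxybenzyl)-5-(4-benzyloxy-3-methoxyphenyl)-4-(hydroxymethyl)oxolan-2-ol, anomers | COc1cc(C[C@H]2C(O)O[C@H](c3ccc(OCc4ccccc4)c(OC)c3)[C@H]2CO)ccc1OCc1ccccc1
F6 | step 7 | (2R,3R)-2-[2-(4-benzyloxy-3-methoxyphenyl)-1,3-dithian-2-yl]-3-(4-benzyloxy-3-methoxybenzyl)butane-1,4-diol | COc1cc(C[C@@H](CO)[C@H](CO)C2(c3ccc(OCc4ccccc4)c(OC)c3)SCCCS2)ccc1OCc1ccccc1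
F7 | step 7 | (2R,3R)-1-(4-benzyloxy-3-methoxyphenyl)-3-(4-benzyloxy-3-methoxybenzyl)-4-hydroxy-2-(hydroxymethyl)butan-1-one | COc1cc(C[C@@H](CO)[C@H](CO)C(=O)c2ccc(OCc3ccccc3)c(OC)c2)ccc1OCc1ccccc1
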